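**Retrosynthetic overview**
- Target ⇒ mono-amide amine + (E)-8-methylnon-6-enoic acid; the last bond made is the unsaturated amide C–N (acyl imidazole coupling).
- Mono-amide amine ⇒ C2-symmetric diamine "divanillylamine" + an 8-methylnonanoyl donor; the key step is a desymmetrising amide C–N formation with a proton-docking acyl donor (a 4-acyloxybenzoic acid).
- Diamine ⇒ divanillin (C=N formation, then hydrogenation) ⇒ 2 × vanillin (oxidative ortho–ortho phenol coupling).
- No ring is formed; both arenes come intact from vanillin. Bond order: biaryl C–C, two benzylic C–N, saturated amide C–N, unsaturated amide C–N.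

Assumption: the target has no stereocentre and no stable biaryl axis (only two ortho substituents), so the only stereo-element is the E C6''=C7'' alkene, bought in with (E)-8-methylnon-6-enoic acid; both C10 acids are catalogue reagents.

**Step 1**
Reactants: 1 vanillin (2 equiv)
Product: 2 divanillin (6,6'-dihydroxy-5,5'-dimethoxy-[1,1'-biphenyl]-3,3'-dicarbaldehyde)
Conditions: FeSO4·7H2O (3 mol%), Na2S2O8 (0.55 equiv), H2O, 50 °C; filter the precipitate
Reagents that add atoms: none
Why: Fe(II)/persulfate oxidises the phenol to its phenoxyl radical, and oxidative phenol dimerisation (radical ortho–ortho C–C coupling) occurs at C5, the only free position ortho to OH (para is blocked by CHO); the dimer precipitates and so escapes over-oxidation.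

**Step 2**
Reactants: 2 divanillin
Product: 4 divanillylamine [5,5'-bis(aminomethyl)-3,3'-dimethoxy-[1,1'-biphenyl]-2,2'-diol], via dioxime 3 (not isolated)
Conditions: NH2OH (50% aq., 2.5 equiv), 7 M NH3/MeOH, 50 °C; then Raney Ni, H2 (10 bar), 50 °C; filter, evaporate, triturate with water
Reagents that add atoms: hydroxylamine (NO)
Why: Aldehyde–hydroxylamine condensation followed by catalytic oxime hydrogenation (C=N reduction and N–O hydrogenolysis) under NH3, which suppresses secondary-amine formation; this is the standard vanillin-to-vanillylamine sequence, and no stereocentre is created.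

**Step 3**
Reactants: 5 8-methylnonanoic acid, 6 4-hydroxybenzoic acid
Product: 8 4-[(8-methylnonanoyl)oxy]benzoic acid, via acyl chloride 7 (not isolated)
Conditions: (COCl)2, cat. DMF, CH2Cl2, 0 °C→rt, evaporate; then 6, pyridine, THF, 0 °C→rt; 1 M HCl work-up; recrystallise
Reagents that add atoms: none
Why: Acid chloride formation and pyridine-mediated O-acylation of the phenol of 6; any mixed anhydride at the CO2H is hydrolysed in the acidic work-up, leaving the crystalline 4-acyloxybenzoic acid (the ester type of the decanoyloxybenzoic acid bleach activators).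

**Step 4**
Reactants: 4 divanillylamine, 8 4-[(8-methylnonanoyl)oxy]benzoic acid
Product: 10 N-{[5'-(aminomethyl)-2,2'-dihydroxy-3,3'-dimethoxy-[1,1'-biphenyl]-5-yl]methyl}-8-methylnonanamide, via ion pair 9 (not isolated)
Conditions: 8 (0.95 equiv, added over 2 h), anhydrous THF (5 mM in 4), 25→40 °C, 16 h; then aq. NaHCO3, extraction (EtOAc/n-BuOH)
Reagents that add atoms: none
Why: Proposed new method: proton-docked, self-limiting acyl transfer — acid 8 (pKa about 4.3) protonates one NH2 of 4 and stays on it as a contact ammonium–carboxylate pair (9) in THF, which holds its para aryl ester (N···C=O span about 7–10 Å, by estimate) within reach of the second NH2 of the same molecule (N···N about 5.5–10 Å), so aminolysis is intramolecular while bimolecular aminolysis of this weakly activated ester is slow at 5 mM; the product keeps its only remaining nitrogen as the ammonium 4-hydroxybenzoate, so it can dock a reagent but has no amine left to receive the acyl group, and the rigid para-phenylene spacer stops the docking nitrogen from reaching its own ester, so a second acylation needs a slow bimolecular event (estimated mono:bis at least 10:1 against 2:1 statistical; untested); closest known reaction types are mono-functionalisation of symmetric diamines through mono-protonation or cyclic anhydrides (internal ammonium carboxylate), aminolysis of 4-acyloxybenzoate active esters, and ion-pair-directed remote functionalisation.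

**Step 5**
Reactants: 10 mono-amide amine, 11 (E)-8-methylnon-6-enoic acid
Product: 13 6'',7''-dihydro-5',5'''-dicapsaicin (target), via acyl imidazole 12 (not isolated)
Conditions: 11 (1.1 equiv), CDI (1.05 equiv), THF, rt, 1 h; then 10, DMF, rt, 12 h; K2CO3/MeOH (30 min), aq. NH4Cl work-up
Reagents that add atoms: none
Why: Amide coupling through the acyl imidazole (CDI activation): the primary benzylic amine is acylated far faster than the hindered, hydrogen-bonded phenols (any aryl ester is cleaved by the K2CO3/MeOH wash), and the E alkene brought in with 11 sees no acid, radical or metal and keeps its geometry.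

**Compound list**
1 | vanillin (4-hydroxy-3-methoxybenzaldehyde) | COc1cc(C=O)ccc1O | starting material
2 | divanillin (6,6'-dihydroxy-5,5'-dimethoxy-[1,1'-biphenyl]-3,3'-dicarbaldehyde) | COc1cc(C=O)cc(-c2cc(C=O)cc(OC)c2O)c1O | intermediate
3 | divanillin (E,E)-dioxime | COc1cc(/C=N/O)cc(-c2cc(/C=N/O)cc(OC)c2O)c1O | intermediate (not isolated)
4 | divanillylamine, 5,5'-bis(aminomethyl)-3,3'-dimethoxy-[1,1'-biphenyl]-2,2'-diol | COc1cc(CN)cc(-c2cc(CN)cc(OC)c2O)c1O | intermediate
5 | 8-methylnonanoic acid | CC(C)CCCCCCC(=O)O | starting material
6 | 4-hydroxybenzoic acid | O=C(O)c1ccc(O)cc1 | starting material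
7 | 8-methylnonanoyl chloride | CC(C)CCCCCCC(=O)Cl | intermediate (not isolated)
8 | 4-[(8-methylnonanoyl)oxy]benzoic acid | CC(C)CCCCCCC(=O)Oc1ccc(cc1)C(=O)O | intermediate
9 | 1:1 ion pair: mono-ammonium of 4 / 4-[(8-methylnonanoyl)oxy]benzoate | COc1cc(C[NH3+])cc(-c2cc(CN)cc(OC)c2O)c1O.CC(C)CCCCCCC(=O)Oc1ccc(cc1)C(=O)[O-] | intermediate (not isolated)
10 | N-{[5'-(aminomethyl)-2,2'-dihydroxy-3,3'-dimethoxy-[1,1'-biphenyl]-5-yl]methyl}-8-methylnonanamide | COc1cc(CN)cc(-c2cc(CNC(=O)CCCCCCC(C)C)cc(OC)c2O)c1O | intermediate
11 | (E)-8-methylnon-6-enoic acid | CC(C)/C=C/CCCCC(=O)O | starting material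
12 | (E)-1-(1H-imidazol-1-yl)-8-methylnon-6-en-1-one | CC(C)/C=C/CCCCC(=O)n1ccnc1 | intermediate (not isolated)
13 | 6'',7''-dihydro-5',5'''-dicapsaicin | COc1cc(CNC(=O)CCCC/C=C/C(C)C)cc(-c2cc(CNC(=O)CCCCCCC(C)C)cc(OC)c2O)c1O | target

**Step count and risks**
Total step count: 5 (steps 1, 2, 4, 5 in line; step 3 makes the acyl donor). Longest linear sequence: 4 steps (1 → 2 → 4 → 10 → 13).

The three steps most likely to fail:

Step 4 (the proposed new step) may drift towards a statistical mixture if ion pairing in THF is loose, if 4 is too insoluble, or if intramolecular delivery is slower than estimated. The fallback is known protecting-group desymmetrisation; it sets out from 4 and comes back at 10. Compound 4 in threefold excess is treated with Boc2O (1 equiv, MeOH, 0 °C; excess 4 is recovered from the aqueous phase) to give tert-butyl N-{[5'-(aminomethyl)-2,2'-dihydroxy-3,3'-dimethoxy-[1,1'-biphenyl]-5-yl]methyl}carbamate F1. Its free amine is acylated with acyl chloride 7 (made as in step 3; EtOAc/aq. NaHCO3) to give tert-butyl N-{[2,2'-dihydroxy-3,3'-dimethoxy-5'-[(8-methylnonanamido)methyl]-[1,1'-biphenyl]-5-yl]methyl}carbamate F2. HCl in dioxane removes the Boc group to give the mono-amide amine hydrochloride F3, and neutralisation with aq. NaHCO3 gives 10.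

Step 2 may suffer from incomplete oximation of the poorly soluble dialdehyde, from secondary-amine by-products, or from an air-sensitive free base. The fallback replaces oxime hydrogenation by reductive alkylation of a carbamate; it sets out from 2 and comes back at 4. Compound 2 is treated with tert-butyl carbamate, Et3SiH and TFA in MeCN at rt to give di-tert-butyl N,N'-[(2,2'-dihydroxy-3,3'-dimethoxy-[1,1'-biphenyl]-5,5'-diyl)bis(methylene)]dicarbamate F4. HCl in dioxane gives divanillylamine dihydrochloride F5, which is neutralised with aq. NaHCO3 to the isoelectric point to give 4.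

Step 5 may suffer from poor solubility of the zwitterionic amino-biphenol or from competing phenol acylation. The fallback is a biocatalytic aminolysis that cannot acylate phenols; it sets out from 11 and comes back at 13. Compound 11 is esterified (MeOH, cat. H2SO4) to methyl (E)-8-methylnon-6-enoate F6, which is reacted with 10 over immobilised Candida antarctica lipase B (2-methyl-2-butanol, 60 °C, molecular sieves) to give 13.

**Further compounds**
F1 | step 4 | tert-butyl N-{[5'-(aminomethyl)-2,2'-dihydroxy-3,3'-dimethoxy-[1,1'-biphenyl]-5-yl]methyl}carbamate | COc1cc(CN)cc(-c2cc(CNC(=O)OC(C)(C)C)cc(OC)c2O)c1O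
F2 | step 4 | tert-butyl N-{[2,2'-dihydroxy-3,3'-dimethoxy-5'-[(8-methylnonanamido)methyl]-[1,1'-biphenyl]-5-yl]methyl}carbamate | COc1cc(CNC(=O)CCCCCCC(C)C)cc(-c2cc(CNC(=O)OC(C)(C)C)cc(OC)c2O)c1O
F3 | step 4 | mono-amide amine hydrochloride (hydrochloride of 10) | COc1cc(CN)cc(-c2cc(CNC(=O)CCCCCCC(C)C)cc(OC)c2O)c1O.Cl
F4 | step 2 | di-tert-butyl N,N'-[(2,2'-dihydroxy-3,3'-dimethoxy-[1,1'-biphenyl]-5,5'-diyl)bis(methylene)]dicarbamate | COc1cc(CNC(=O)OC(C)(C)C)cc(-c2cc(CNC(=O)OC(C)(C)C)cc(OC)c2O)c1O
F5 | step 2 | divanillylamine dihydrochloride | COc1cc(CN)cc(-c2cc(CN)cc(OC)c2O)c1O.Cl.Cl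
F6 | step 5 | methyl (E)-8-methylnon-6-enoate | CC(C)/C=C/CCCCC(=O)OC
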